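The readings are calculated for substances that don't exist, and the scatter is random.

The dusk plateau, read as 68 % of 20 mM E, is 0.971 of the 14 mM J charged, so the readings fit one J spent per E, with J the limiting reagent in the dusk run. The midnight run, with 32 mM J, reads 99 %, 102 % and 98 % from 2.00 h on, which is the E charged within a scatter of 1.5 percentage points.

| setting | dusk | midnight | flask |
|---|---|---|---|
| E | 20 mM | 20 mM | 20 mM |
| J | 14 mM | 32 mM | 21.0 mM |
| Q | 0.44 mM | 0.44 mM | 0.44 mM |
| remark | run made earlier | run made earlier |  |

- dusk (time / h: X / %): 0.667: 55; 1.33: 63; 2.00: 68; 2.50: 67; 3.00: 68
- midnight (time / h: X / %): 0.667: 86; 1.33: 99; 2.00: 99; 2.50: 102; 3.00: 98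

(each reading ± 1.5 percentage points)

1. apparent order in J when 50 % of the E are converted (percent change of the rate of making X for one percent more J charged)
2. apparent order in Q when 50 % of the E are converted (percent change of the rate of making X for one percent more Q charged)

- no earlier run changes the charge of Q; that part of a forecast is a guess

What stands in the flask at the moment asked about? With one J per E, 50 % conversion leaves c_E at 0.0100 M and c_J at 0.0110 M.

How far does one percent more J move c_J there? The extra J is added to what remains, so c_J rises by the charge over the remainder. This ratio, J charged over J left at a given conversion, is the J lever, and in this flask it is 1.91.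

What reaches the rate? At a fixed conversion, with c_E the same, the apparent order in J is the lever times the local order in c_J. Local order zero gives zero, and local order one gives the lever itself. At 0.667 h the midnight run reads 86 % and the dusk run 55 %, so c_J clearly acts. The reckoning here commits to the upper end, near the lever, and has no reading on Q.

The forecast stands a little lower than the lever, with 1.8 (1.4 to 2.1) for "perhaps a slight shortfall in J". For Q it guesses 1 (0.5 to 1.2).

The flask gives 1.5 in J and 1.5 in Q, the latter above the forecast's high end.

    J + Q → D (k = 434 M⁻¹ min⁻¹)
    E + D → Z (k = 240 M⁻¹ min⁻¹)
    Z ⇌ Q + X (K = 0.0230 M, k = 7.65 min⁻¹)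
    Q ⇌ L (K = 12.1, k = 0.121 min⁻¹)

At 0.250 h, near the 0.292 h at which that conversion is reached, L holds 34.1 % of the catalyst charged and free Q 16.3 %. Divided by the lever, the order in J leaves a local order in c_J of 0.772, below one. In the dusk run, 4.00 mM J stands at the same conversion, and the lever is 3.50.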